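(The constants used here come from no measurement; what happens was integrated by code.)

Every nucleophile charged stays in the count: free, protonated, dormant, or built into target and side product.

    electrophile + nucleophile → acid set free + target (k1 = 1.1 M⁻¹ min⁻¹)
    nucleophile + acid set free ⇌ protonated nucleophile, settled at all times (K2 = 700 M⁻¹)
    acid set free + target → side product (k3 = 1.4 M⁻¹ min⁻¹)
    acid set free → by-product carried off (k4 = 0.12 min⁻¹)
    nucleophile ⇌ dormant form (K5 = 13, k5 = 0.28 min⁻¹)

| flask | electrophile | nucleophile | time |
|---|---|---|---|
| delta | 0.20 M | 0.200 M | 12 min |
| beta | 0.20 M | 0.340 M | 12 min |
| theta | 0.20 M | 0.260 M | 12 min |
- part of the electrophile that has reacted at the end, delta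
- part of the electrophile that has reacted at the end, beta
- part of the electrophile that has reacted at the end, theta
- what raising the concentration of nucleophile from its lowest to its highest value here does to the part of the electrophile that has reacted (changes below 5 percentage points count as none) (it falls / no change / it rises)

I count in equivalents of the electrophile charge and ask what one coupling costs in nucleophile. The coupling takes one. The acid set free takes a second, because the equilibrium constant of step 2 times the starting nucleophile is 140.

Dormancy takes a further share. At the charge, the half-life of nucleophile is 2.48 min toward the dormant form and 3.15 min toward coupling. Their ratio is the dormancy toll, the nucleophile lost to the dormant form per coupling: 1.27. Delta, theta and beta share the electrophile charge, so they share this toll.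

The way back has a half-life of 32.2 min, longer than the 12 min of the run, so I book dormant nucleophile as lost. The run holds 4.84 dormancy half-lives, so I book the charge as paid out by the end. One coupling then costs 3.27 equivalents, and nucleophile is the limiting reagent even in delta, where the charges are equal.

My table gives equivalents charged, then the part reacted:

- delta: 1.00, then 30.6%
- theta: 1.30, then 39.7%
- beta: 1.70, then 51.9%

Reading down, delta to beta gains 21 percentage points, more than the 5 points that counts as a change, so I say the part reacted rises. Reading across, I trust the beta row least, because it takes the electrophile furthest down, and I took the toll at the charge.

The forecast says 32% for delta, 40% for theta and 49.5% for beta, and also it rises. Its grounds are a stepwise balance in which free nucleophile collapses and “the reaction nearly stalls”. It stands below my figure for beta and slightly above mine for delta and theta.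

The flask gives 33.1% for delta, 41.2% for theta and 51.0% for beta; from delta to beta it rises, by 18 points. Free nucleophile ends at 3.38% of its charge in delta and 3.49% in beta. The neighbour flask with 0.80 M of nucleophile has the same toll, and a flat cost would ask for 122% of the electrophile. That flask reads 87.1%, and it holds 2.47 of dormant form per electrophile reacted, against the toll of 1.27.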